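A direct plan would open an enantiopure 2,2-disubstituted oxetane A1 with hydrogen peroxide to a tertiary hydroperoxide, close this onto a methyl ketone as the 3-methoxy-1,2-dioxolane A2, add the acetate arm to the derived peroxycarbenium ion with a silyl ketene acetal, and then build the triene by olefination. Its weakest steps would be:
- the C–C bond formation at C3, because the cation would see only a methyl group against an alkyl chain at C5 and would give both C3 epimers;
- the Lewis acid perhydrolysis of the oxetane, which would need anhydrous H2O2 and could lose configuration through an open tertiary cation;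
- the long run of functional group changes needed to reach the oxetane and the peroxyketal, which would add steps but no complexity.

The new route disconnects both C–O bonds of the peroxide, O–C5 and O–C3, back to O2 and an acyclic bis-allylic alcohol, and places a temporary hydroxyl on C4, the ring CH2 that lies between the two tetrasubstituted carbons of the 1,2-dioxolane. In one flask, a hydroxyl-directed singlet-oxygen ene reaction creates the C5 hydroperoxide and a hydroxyl-controlled 5-exo cycloperoxymercuration closes the ring at C3, so both centres are set by 1,2-induction from one easily made carbinol instead of by telling a methyl from a chain. The C4–O and C–Hg bonds are then excised. No peroxycarbenium ion, no substitution at a tertiary carbon and no oxetane are involved.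

Key step: step 4

Remark: in the comments C3, C4, C5 and C1′–C15′ are the ring and side-chain atoms of the target; the antipode of the ligand in step 3 that gives the 9S carbinol is assumed to be fixed beforehand on a racemic sample.

Step 1
Reactants: 1 4-[(tert-butyldimethylsilyl)oxy]butanal
Product: 2 4-[(tert-butyldimethylsilyl)oxy]-2-methylidenebutanal
Conditions: 37% aq. HCHO (1.2 equiv), pyrrolidine (10 mol %), EtCO2H (10 mol %), i-PrOH, 45 °C
Reagents that add atoms: formaldehyde, C=O
Why: Organocatalytic α-methylenation (Mannich condensation with formaldehyde, then loss of the amine) turns the α-CH2 of 1 into the 1,1-disubstituted alkene that will later carry the C3 methyl group, and neither the silyl ether nor any stereocentre is involved.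

Step 2
Reactants: 3 methyl 7-oxoheptanoate; 4 ethyltriphenylphosphonium iodide
Product: 8 methyl (7Z)-8-iodonon-7-enoate, via ethylidenetriphenylphosphorane 5 (not isolated), via (1-iodoethyl)triphenylphosphonium iodide 6 (not isolated), via (1-iodoethylidene)triphenylphosphorane 7 (not isolated)
Conditions: 4 (1.3 equiv), n-BuLi, THF, 0 °C; I2, −78 °C; NaN(SiMe3)2, −78 °C; then 3, −78 → −20 °C
Reagents that add atoms: iodine, II
Why: In this Stork–Zhao-type Wittig olefination the unstabilised α-iodo ylide 7, formed by iodination of ylide 5 and deprotonation of salt 6, should add to the aldehyde under kinetic control through the cis-oxaphosphetane so that iodine ends cis to the chain (7Z), while the methyl ester is inert at −78 °C.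

Step 3
Reactants: 8 methyl (7Z)-8-iodonon-7-enoate; 2 4-[(tert-butyldimethylsilyl)oxy]-2-methylidenebutanal
Product: 11 methyl (7Z,9S)-12-[(tert-butyldimethylsilyl)oxy]-9-hydroxy-8-methyl-10-methylidenedodec-7-enoate, via alkenylchromium species 9 (not isolated), via trimethylsilyl ether 10 (not isolated)
Conditions: CrCl2 (10 mol %), N-[2-(4-isopropyl-4,5-dihydro-1,3-oxazol-2-yl)phenyl]methanesulfonamide (one enantiomer, 12 mol %), Et3N (20 mol %), NiCl2·(2,9-dimethyl-1,10-phenanthroline) (2 mol %), Mn (2 equiv), Me3SiCl (2 equiv), LiCl, MeCN, 25 °C; then K2CO3, MeOH, 0 °C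
Reagents that add atoms: none
Why: In this catalytic asymmetric Nozaki–Hiyama–Kishi reaction zerovalent nickel inserts into the C–I bond with retention of the Z geometry, transmetalation gives alkenylchromium 9, whose sulfonamide ligand selects one face of aldehyde 2 and so sets the C9 carbinol (the future C4 relay) under reagent control, Me3SiCl releasing chromium as silyl ether 10, which methanolysis cleaves without touching the ester or the tert-butyldimethylsilyl ether.

Step 4
Reactants: 11 methyl (7Z,9S)-12-[(tert-butyldimethylsilyl)oxy]-9-hydroxy-8-methyl-10-methylidenedodec-7-enoate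
Product: 13 methyl (6E)-7-[(3S,4R,5S)-5-[(acetoxymercurio)methyl]-5-{2-[(tert-butyldimethylsilyl)oxy]ethyl}-4-hydroxy-3-methyl-1,2-dioxolan-3-yl]hept-6-enoate, via allylic hydroperoxide 12 (not isolated)
Conditions: O2, 5,10,15,20-tetraphenylporphyrin (0.5 mol %), CH2Cl2, 0 °C, white LED; then Ar purge, Hg(OAc)2 (1.05 equiv), 0 °C, dark
Reagents that add atoms: oxygen, O=O; mercury diacetate, CC(=O)O[Hg]OC(C)=O
Why: Sensitised photooxygenation generates 1O2, which attacks the electron-rich (Z)-trisubstituted C7=C8 alkene of 11 in a hydroxyl-directed Schenck ene reaction: with C9–H held in the alkene plane by A(1,3) strain against the cis C6 methylene, the C9 hydroxyl hydrogen-bonds the incoming oxygen, which bonds to C8 on that face and takes a hydrogen from C6, so the tertiary hydroperoxide 12 (target C5) should form threo to the carbinol with the alkene moved to C6=C7 (E). Hg(OAc)2 then activates the 1,1-disubstituted C10=CH2 alkene and the hydroperoxide adds to its substituted carbon anti to mercury (cycloperoxymercuration, Markovnikov), which closes the 1,2-dioxolane in 5-exo-trig mode and forms the second tertiary C–OO bond (target C3). The closest known reactions are the hydroxyl-directed ene reaction of chiral allylic alcohols, which gives threo-β-hydroxy allylic hydroperoxides, and the cycloperoxymercuration of unsaturated hydroperoxides to (mercuriomethyl)-1,2-dioxolanes. C5 is controlled by the C9 carbinol through the hydrogen-bonded ene transition state, and C3 by the same carbinol through the inside-alkoxy conformation of the mercuration (C9–O eclipsing the alkene, C9–H next to the silyloxyethyl arm, the peroxide tether perpendicular), which places CH2Hg cis to the hydroxyl. Because the hydroxyl thus ends cis to the chain at C5 and cis to the future methyl group at C3, the two methyl groups come out trans, and the 9S configuration of 11 translates into 3R,5S of the target. The step needs 1O2 to choose the trisubstituted over the 1,1-disubstituted alkene, abstraction from C6 and not from the C8 methyl group, and 5-exo closure in preference to 5-endo attack on C6=C7; the higher nucleophilicity of the trisubstituted alkene, the cis effect reinforced by the Z geometry, and the greater reactivity of 1,1-disubstituted alkenes toward Hg(OAc)2 should secure these, and no strong acid is added so that the organomercurial does not equilibrate.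

Step 5
Reactants: 13 methyl (6E)-7-[(3S,4R,5S)-5-[(acetoxymercurio)methyl]-5-{2-[(tert-butyldimethylsilyl)oxy]ethyl}-4-hydroxy-3-methyl-1,2-dioxolan-3-yl]hept-6-enoate
Product: 14 methyl 7-[(3S,4R,5S)-5-[(acetoxymercurio)methyl]-5-{2-[(tert-butyldimethylsilyl)oxy]ethyl}-4-hydroxy-3-methyl-1,2-dioxolan-3-yl]heptanoate
Conditions: KO2C–N=N–CO2K (10 equiv), AcOH (20 equiv), MeOH, 0 → 25 °C
Reagents that add atoms: none
Why: Diimide reduction transfers H2 to the C6=C7 alkene in a concerted syn fashion that leaves the O–O and C–Hg bonds alone (catalytic hydrogenation would not), and it is placed here so that the two later radical reductions meet no alkene within reach.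

Step 6
Reactants: 14 methyl 7-[(3S,4R,5S)-5-[(acetoxymercurio)methyl]-5-{2-[(tert-butyldimethylsilyl)oxy]ethyl}-4-hydroxy-3-methyl-1,2-dioxolan-3-yl]heptanoate
Product: 15 methyl 7-[(3S,4R,5S)-5-{2-[(tert-butyldimethylsilyl)oxy]ethyl}-4-hydroxy-3,5-dimethyl-1,2-dioxolan-3-yl]heptanoate
Conditions: NaBH4 (2 equiv), THF–aq. NaHCO3, −10 °C
Reagents that add atoms: none
Why: In this reductive demercuration hydride converts C–HgOAc into C–HgH, which collapses through the primary alkyl radical to the C3 methyl group as in the known reductions of (mercuriomethyl)-1,2-dioxolanes, the cold buffered medium limiting both epoxide formation from the β-peroxyalkyl radical and base-induced fragmentation of the β-hydroxy peroxide, and no stereocentre is touched.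

Step 7
Reactants: 15 methyl 7-[(3S,4R,5S)-5-{2-[(tert-butyldimethylsilyl)oxy]ethyl}-4-hydroxy-3,5-dimethyl-1,2-dioxolan-3-yl]heptanoate
Product: 16 methyl 7-[(3S,4R,5S)-5-{2-[(tert-butyldimethylsilyl)oxy]ethyl}-3,5-dimethyl-4-[(phenoxycarbonothioyl)oxy]-1,2-dioxolan-3-yl]heptanoate
Conditions: PhOC(S)Cl (3 equiv), DMAP (4 equiv), MeCN, 40 °C
Reagents that add atoms: O-phenyl carbonochloridothioate, S=C(Cl)Oc1ccccc1
Why: DMAP-catalysed acylation of the hindered C4 hydroxyl gives the thionocarbonate needed for radical deoxygenation under neutral conditions, which avoid the alkoxide that could fragment the β-hydroxy peroxide.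

Step 8
Reactants: 16 methyl 7-[(3S,4R,5S)-5-{2-[(tert-butyldimethylsilyl)oxy]ethyl}-3,5-dimethyl-4-[(phenoxycarbonothioyl)oxy]-1,2-dioxolan-3-yl]heptanoate
Product: 17 methyl 7-[(3S,5S)-5-{2-[(tert-butyldimethylsilyl)oxy]ethyl}-3,5-dimethyl-1,2-dioxolan-3-yl]heptanoate
Conditions: Bu3SnH (2 equiv), AIBN (0.2 equiv), toluene, 80 °C
Reagents that add atoms: none
Why: In this Barton–McCombie deoxygenation Bu3Sn• adds to the C=S group, the C4–O bond fragments and the ring radical takes hydrogen from Bu3SnH, the radical orbital lying perpendicular to the in-ring O–O bond so that attack on the peroxide should be slow (4-halo- and 4-mercurio-1,2-dioxolanes are reduced at C4 in the same way), which removes the relay oxygen and leaves C3 and C5 untouched.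

Step 9
Reactants: 17 methyl 7-[(3S,5S)-5-{2-[(tert-butyldimethylsilyl)oxy]ethyl}-3,5-dimethyl-1,2-dioxolan-3-yl]heptanoate
Product: 18 7-[(3S,5S)-5-{2-[(tert-butyldimethylsilyl)oxy]ethyl}-3,5-dimethyl-1,2-dioxolan-3-yl]heptanal
Conditions: i-Bu2AlH (1.1 equiv), CH2Cl2, −78 °C; MeOH, aq. KNaC4H4O6
Reagents that add atoms: none
Why: Partial reduction of the ester with i-Bu2AlH stops at the aldehyde because the tetrahedral aluminium hemiacetal survives at −78 °C until the quench, and hindered dialkyl peroxides tolerate the reagent at this temperature.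

Step 10
Reactants: 18 7-[(3S,5S)-5-{2-[(tert-butyldimethylsilyl)oxy]ethyl}-3,5-dimethyl-1,2-dioxolan-3-yl]heptanal; 19 2,2′-methylenebis(4,4,5,5-tetramethyl-1,3,2-dioxaborolane)
Product: 21 tert-butyl{2-[(3S,5S)-3,5-dimethyl-5-[(7E)-8-(4,4,5,5-tetramethyl-1,3,2-dioxaborolan-2-yl)oct-7-en-1-yl]-1,2-dioxolan-3-yl]ethoxy}dimethylsilane, via lithiated diborylmethane 20 (not isolated)
Conditions: 19 (1.3 equiv), lithium 2,2,6,6-tetramethylpiperidide (1.25 equiv), THF, 0 °C; then 18, −78 → 25 °C
Reagents that add atoms: none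
Why: In this boron–Wittig olefination the α-boryl carbanion 20 adds to the aldehyde and syn elimination of the B–O unit should give the (E)-alkenylboronate (C7′=C8′) under steric control, the stabilised carbanion being too weak a reductant to attack the O–O bond.

Step 11
Reactants: 22 (3Z)-hex-3-en-1-ol
Product: 23 (3Z)-hex-3-enal
Conditions: Dess–Martin periodinane (1.2 equiv), NaHCO3, CH2Cl2, 0 °C; used crude
Reagents that add atoms: none
Why: Buffered Dess–Martin oxidation of the homoallylic alcohol stops at the β,γ-unsaturated aldehyde, which is used at once so that the Z alkene does not move into conjugation.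

Step 12
Reactants: 23 (3Z)-hex-3-enal
Product: 24 (1E,4Z)-1-iodohepta-1,4-diene
Conditions: CrCl2 (6 equiv), CHI3 (2 equiv), THF–1,4-dioxane, 0 → 25 °C
Reagents that add atoms: iodoform, IC(I)I
Why: In the Takai olefination the geminal dichromium species formed from CHI3 and CrCl2 adds to the aldehyde and eliminates to the (E)-iodoalkene under steric control, the remote Z alkene being untouched.

Step 13
Reactants: 21 tert-butyl{2-[(3S,5S)-3,5-dimethyl-5-[(7E)-8-(4,4,5,5-tetramethyl-1,3,2-dioxaborolan-2-yl)oct-7-en-1-yl]-1,2-dioxolan-3-yl]ethoxy}dimethylsilane; 24 (1E,4Z)-1-iodohepta-1,4-diene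
Product: 25 tert-butyl{2-[(3S,5S)-3,5-dimethyl-5-[(7E,9E,12Z)-pentadeca-7,9,12-trien-1-yl]-1,2-dioxolan-3-yl]ethoxy}dimethylsilane
Conditions: Pd(PPh3)4 (5 mol %), 24 (1.3 equiv), 3 M aq. K3PO4 (3 equiv), THF, 40 °C
Reagents that add atoms: none
Why: Suzuki–Miyaura cross-coupling (oxidative addition of zerovalent palladium to the C–I bond, base-assisted transmetalation from boron, reductive elimination) proceeds with retention at both alkenyl carbons and so forms the C8′–C9′ bond with the 7E,9E-diene beside the 12Z alkene, the hindered dialkyl peroxide being expected to survive as in other palladium couplings of peroxide-containing partners.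

Step 14
Reactants: 25 tert-butyl{2-[(3S,5S)-3,5-dimethyl-5-[(7E,9E,12Z)-pentadeca-7,9,12-trien-1-yl]-1,2-dioxolan-3-yl]ethoxy}dimethylsilane
Product: 26 2-[(3S,5S)-3,5-dimethyl-5-[(7E,9E,12Z)-pentadeca-7,9,12-trien-1-yl]-1,2-dioxolan-3-yl]ethan-1-ol
Conditions: HF·pyridine, pyridine, THF, 0 → 25 °C
Reagents that add atoms: none
Why: Fluoride-induced desilylation, driven by the strength of the Si–F bond, frees the primary alcohol under buffered conditions that leave the triene and the peroxide intact.

Step 15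
Reactants: 26 2-[(3S,5S)-3,5-dimethyl-5-[(7E,9E,12Z)-pentadeca-7,9,12-trien-1-yl]-1,2-dioxolan-3-yl]ethan-1-ol
Product: 27 2-[(3R,5S)-3,5-dimethyl-5-[(7E,9E,12Z)-pentadeca-7,9,12-trien-1-yl]-1,2-dioxolan-3-yl]acetaldehyde
Conditions: Dess–Martin periodinane (1.3 equiv), NaHCO3, CH2Cl2, 0 °C
Reagents that add atoms: none
Why: Buffered Dess–Martin oxidation gives the aldehyde without acid or base strong enough to open the ring by enolisation and β-elimination, so C3 keeps its configuration (its descriptor becomes R only through the priorities) and the triene is untouched.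

Step 16
Reactants: 27 2-[(3R,5S)-3,5-dimethyl-5-[(7E,9E,12Z)-pentadeca-7,9,12-trien-1-yl]-1,2-dioxolan-3-yl]acetaldehyde
Product: 28 2-[(3R,5S)-3,5-dimethyl-5-[(7E,9E,12Z)-pentadeca-7,9,12-trien-1-yl]-1,2-dioxolan-3-yl]acetic acid
Conditions: NaClO2 (3 equiv), NaH2PO4 (4 equiv), 2-methylbut-2-ene (30 equiv), t-BuOH–H2O, 0 °C
Reagents that add atoms: sodium chlorite, [Na+].[O-]Cl=O
Why: In the Pinnick oxidation chlorous acid adds to the aldehyde and fragments to the carboxylic acid and HOCl, which the excess of 2-methylbut-2-ene traps before it can attack the triene, and at about pH 4 neither stereocentre nor the peroxide is affected, giving the target.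

**Compound list**
1 | 4-[(tert-butyldimethylsilyl)oxy]butanal | O=CCCCO[Si](C)(C)C(C)(C)C | starting material
2 | 4-[(tert-butyldimethylsilyl)oxy]-2-methylidenebutanal | C=C(C=O)CCO[Si](C)(C)C(C)(C)C | intermediate
3 | methyl 7-oxoheptanoate | COC(=O)CCCCCC=O | starting material
4 | ethyltriphenylphosphonium iodide | CC[P+](c1ccccc1)(c1ccccc1)c1ccccc1.[I-] | starting material
5 | ethylidenetriphenylphosphorane | CC=P(c1ccccc1)(c1ccccc1)c1ccccc1 | intermediate
6 | (1-iodoethyl)triphenylphosphonium iodide | CC(I)[P+](c1ccccc1)(c1ccccc1)c1ccccc1.[I-] | intermediate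
7 | (1-iodoethylidene)triphenylphosphorane | CC(I)=P(c1ccccc1)(c1ccccc1)c1ccccc1 | intermediate
8 | methyl (7Z)-8-iodonon-7-enoate | COC(=O)CCCCC/C=C(\I)C | intermediate
9 | methyl (7Z)-8-(dichlorochromio)non-7-enoate (alkenylchromium species, further ligands omitted) | COC(=O)CCCCC/C=C(\[Cr](Cl)Cl)C | intermediate
10 | methyl (7Z,9S)-12-[(tert-butyldimethylsilyl)oxy]-8-methyl-10-methylidene-9-[(trimethylsilyl)oxy]dodec-7-enoate | COC(=O)CCCCC/C=C(C)\[C@@H](O[Si](C)(C)C)C(=C)CCO[Si](C)(C)C(C)(C)C | intermediate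
11 | methyl (7Z,9S)-12-[(tert-butyldimethylsilyl)oxy]-9-hydroxy-8-methyl-10-methylidenedodec-7-enoate | COC(=O)CCCCC/C=C(C)\[C@@H](O)C(=C)CCO[Si](C)(C)C(C)(C)C | intermediate
12 | methyl (6E,8S,9S)-12-[(tert-butyldimethylsilyl)oxy]-8-hydroperoxy-9-hydroxy-8-methyl-10-methylidenedodec-6-enoate | COC(=O)CCCC/C=C/[C@](C)(OO)[C@@H](O)C(=C)CCO[Si](C)(C)C(C)(C)C | intermediate
13 | methyl (6E)-7-[(3S,4R,5S)-5-[(acetoxymercurio)methyl]-5-{2-[(tert-butyldimethylsilyl)oxy]ethyl}-4-hydroxy-3-methyl-1,2-dioxolan-3-yl]hept-6-enoate | COC(=O)CCCC/C=C/[C@@]1(C)[C@@H](O)[C@](C[Hg]OC(C)=O)(CCO[Si](C)(C)C(C)(C)C)OO1 | intermediate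
14 | methyl 7-[(3S,4R,5S)-5-[(acetoxymercurio)methyl]-5-{2-[(tert-butyldimethylsilyl)oxy]ethyl}-4-hydroxy-3-methyl-1,2-dioxolan-3-yl]heptanoate | COC(=O)CCCCCC[C@@]1(C)[C@@H](O)[C@](C[Hg]OC(C)=O)(CCO[Si](C)(C)C(C)(C)C)OO1 | intermediate
15 | methyl 7-[(3S,4R,5S)-5-{2-[(tert-butyldimethylsilyl)oxy]ethyl}-4-hydroxy-3,5-dimethyl-1,2-dioxolan-3-yl]heptanoate | COC(=O)CCCCCC[C@@]1(C)[C@@H](O)[C@](C)(CCO[Si](C)(C)C(C)(C)C)OO1 | intermediate
16 | methyl 7-[(3S,4R,5S)-5-{2-[(tert-butyldimethylsilyl)oxy]ethyl}-3,5-dimethyl-4-[(phenoxycarbonothioyl)oxy]-1,2-dioxolan-3-yl]heptanoate | COC(=O)CCCCCC[C@@]1(C)[C@@H](OC(=S)Oc2ccccc2)[C@](C)(CCO[Si](C)(C)C(C)(C)C)OO1 | intermediate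
17 | methyl 7-[(3S,5S)-5-{2-[(tert-butyldimethylsilyl)oxy]ethyl}-3,5-dimethyl-1,2-dioxolan-3-yl]heptanoate | COC(=O)CCCCCC[C@@]1(C)C[C@](C)(CCO[Si](C)(C)C(C)(C)C)OO1 | intermediate
18 | 7-[(3S,5S)-5-{2-[(tert-butyldimethylsilyl)oxy]ethyl}-3,5-dimethyl-1,2-dioxolan-3-yl]heptanal | O=CCCCCCC[C@@]1(C)C[C@](C)(CCO[Si](C)(C)C(C)(C)C)OO1 | intermediate
19 | 2,2′-methylenebis(4,4,5,5-tetramethyl-1,3,2-dioxaborolane) | CC1(C)OB(CB2OC(C)(C)C(C)(C)O2)OC1(C)C | starting material
20 | [bis(4,4,5,5-tetramethyl-1,3,2-dioxaborolan-2-yl)methyl]lithium | [Li]C(B1OC(C)(C)C(C)(C)O1)B1OC(C)(C)C(C)(C)O1 | intermediate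
21 | tert-butyl{2-[(3S,5S)-3,5-dimethyl-5-[(7E)-8-(4,4,5,5-tetramethyl-1,3,2-dioxaborolan-2-yl)oct-7-en-1-yl]-1,2-dioxolan-3-yl]ethoxy}dimethylsilane | CC1(C)OB(/C=C/CCCCCC[C@@]2(C)C[C@](C)(CCO[Si](C)(C)C(C)(C)C)OO2)OC1(C)C | intermediate
22 | (3Z)-hex-3-en-1-ol | CC/C=C\CCO | starting material
23 | (3Z)-hex-3-enal | CC/C=C\CC=O | intermediate
24 | (1E,4Z)-1-iodohepta-1,4-diene | CC/C=C\C/C=C/I | intermediate
25 | tert-butyl{2-[(3S,5S)-3,5-dimethyl-5-[(7E,9E,12Z)-pentadeca-7,9,12-trien-1-yl]-1,2-dioxolan-3-yl]ethoxy}dimethylsilane | CC/C=C\C/C=C/C=C/CCCCCC[C@@]1(C)C[C@](C)(CCO[Si](C)(C)C(C)(C)C)OO1 | intermediate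
26 | 2-[(3S,5S)-3,5-dimethyl-5-[(7E,9E,12Z)-pentadeca-7,9,12-trien-1-yl]-1,2-dioxolan-3-yl]ethan-1-ol | CC/C=C\C/C=C/C=C/CCCCCC[C@@]1(C)C[C@](C)(CCO)OO1 | intermediate
27 | 2-[(3R,5S)-3,5-dimethyl-5-[(7E,9E,12Z)-pentadeca-7,9,12-trien-1-yl]-1,2-dioxolan-3-yl]acetaldehyde | CC/C=C\C/C=C/C=C/CCCCCC[C@@]1(C)C[C@](C)(CC=O)OO1 | intermediate
28 | 2-[(3R,5S)-3,5-dimethyl-5-[(7E,9E,12Z)-pentadeca-7,9,12-trien-1-yl]-1,2-dioxolan-3-yl]acetic acid | CC/C=C\C/C=C/C=C/CCCCCC[C@@]1(C)C[C@](C)(CC(=O)O)OO1 | target

**Count and risks**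
Total steps: 16. Longest linear sequence: 13 (steps 2–10 and 13–16).

Step 4. The ring closure could lose its stereocontrol if the mercuration became reversible and equilibrated the C3 epimers, or the hydroperoxide could be captured by the C6=C7 alkene. From 11 the photooxygenation would then be run alone and hydroperoxide 12 isolated. Kinetic iodocyclisation (I2, NaHCO3, MeCN, 0 °C) would give methyl (6E)-7-[(3S,4R,5S)-5-{2-[(tert-butyldimethylsilyl)oxy]ethyl}-4-hydroxy-5-(iodomethyl)-3-methyl-1,2-dioxolan-3-yl]hept-6-enoate F1. Diimide would give the saturated methyl 7-[(3S,4R,5S)-5-{2-[(tert-butyldimethylsilyl)oxy]ethyl}-4-hydroxy-5-(iodomethyl)-3-methyl-1,2-dioxolan-3-yl]heptanoate F2, and PhOC(S)Cl with DMAP would give methyl 7-[(3S,4R,5S)-5-{2-[(tert-butyldimethylsilyl)oxy]ethyl}-5-(iodomethyl)-3-methyl-4-[(phenoxycarbonothioyl)oxy]-1,2-dioxolan-3-yl]heptanoate F3. A single Bu3SnH reduction would then remove iodine and the C4 oxygen together and return to the route at 17.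

Step 8. The C4 radical could open the ring, or deoxygenation at this doubly neopentyl position could stay incomplete. From 15, Dess–Martin oxidation would give methyl 7-[(3S,5S)-5-{2-[(tert-butyldimethylsilyl)oxy]ethyl}-3,5-dimethyl-4-oxo-1,2-dioxolan-3-yl]heptanoate F4. Condensation with 4-methylbenzenesulfonohydrazide would give methyl 7-[(3S,5S)-5-{2-[(tert-butyldimethylsilyl)oxy]ethyl}-3,5-dimethyl-4-{2-[(4-methylphenyl)sulfonyl]hydrazinylidene}-1,2-dioxolan-3-yl]heptanoate F5. Reduction of F5 with catecholborane followed by NaOAc (hydride-based deoxygenation of the tosylhydrazone) would return to the route at 17.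

Step 3. The alkenylchromium addition could give too little facial selectivity, which would erode the absolute configuration of everything that follows. From 8 and 2 the coupling would be run without chiral ligand (CrCl2, NiCl2 cat., DMSO) to racemic methyl (7Z)-12-[(tert-butyldimethylsilyl)oxy]-9-hydroxy-8-methyl-10-methylidenedodec-7-enoate F6. Dess–Martin oxidation would give methyl (7Z)-12-[(tert-butyldimethylsilyl)oxy]-8-methyl-10-methylidene-9-oxododec-7-enoate F7, and Corey–Bakshi–Shibata reduction (oxazaborolidine catalyst, catecholborane, −78 °C) would return to the route at 11.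

**Further compounds**
F1 | step 4 | methyl (6E)-7-[(3S,4R,5S)-5-{2-[(tert-butyldimethylsilyl)oxy]ethyl}-4-hydroxy-5-(iodomethyl)-3-methyl-1,2-dioxolan-3-yl]hept-6-enoate | COC(=O)CCCC/C=C/[C@@]1(C)[C@@H](O)[C@](CI)(CCO[Si](C)(C)C(C)(C)C)OO1
F2 | step 4 | methyl 7-[(3S,4R,5S)-5-{2-[(tert-butyldimethylsilyl)oxy]ethyl}-4-hydroxy-5-(iodomethyl)-3-methyl-1,2-dioxolan-3-yl]heptanoate | COC(=O)CCCCCC[C@@]1(C)[C@@H](O)[C@](CI)(CCO[Si](C)(C)C(C)(C)C)OO1
F3 | step 4 | methyl 7-[(3S,4R,5S)-5-{2-[(tert-butyldimethylsilyl)oxy]ethyl}-5-(iodomethyl)-3-methyl-4-[(phenoxycarbonothioyl)oxy]-1,2-dioxolan-3-yl]heptanoate | COC(=O)CCCCCC[C@@]1(C)[C@@H](OC(=S)Oc2ccccc2)[C@](CI)(CCO[Si](C)(C)C(C)(C)C)OO1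
F4 | step 8 | methyl 7-[(3S,5S)-5-{2-[(tert-butyldimethylsilyl)oxy]ethyl}-3,5-dimethyl-4-oxo-1,2-dioxolan-3-yl]heptanoate | COC(=O)CCCCCC[C@@]1(C)C(=O)[C@](C)(CCO[Si](C)(C)C(C)(C)C)OO1
F5 | step 8 | methyl 7-[(3S,5S)-5-{2-[(tert-butyldimethylsilyl)oxy]ethyl}-3,5-dimethyl-4-{2-[(4-methylphenyl)sulfonyl]hydrazinylidene}-1,2-dioxolan-3-yl]heptanoate | COC(=O)CCCCCC[C@@]1(C)C(=NNS(=O)(=O)c2ccc(C)cc2)[C@](C)(CCO[Si](C)(C)C(C)(C)C)OO1
F6 | step 3 | methyl (7Z)-12-[(tert-butyldimethylsilyl)oxy]-9-hydroxy-8-methyl-10-methylidenedodec-7-enoate (racemate) | COC(=O)CCCCC/C=C(C)\C(O)C(=C)CCO[Si](C)(C)C(C)(C)C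
F7 | step 3 | methyl (7Z)-12-[(tert-butyldimethylsilyl)oxy]-8-methyl-10-methylidene-9-oxododec-7-enoate | COC(=O)CCCCC/C=C(C)\C(=O)C(=C)CCO[Si](C)(C)C(C)(C)C
A1 | direct plan | (2R)-2,4-dimethyl-2-(oct-7-en-1-yl)oxetane | C=CCCCCCC[C@]1(C)CC(C)O1
A2 | direct plan | (5S)-3-methoxy-3,5-dimethyl-5-(oct-7-en-1-yl)-1,2-dioxolane | C=CCCCCCC[C@@]1(C)CC(C)(OC)OO1
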